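**Retrosynthetic overview**
1. Target 17 ⇐ Wittig methylenation of decalone 16 (C3=O → C3=CH2).
2. 16 ⇐ one cationic cascade from acyclic bis-bromohydrin 14: ring B (bromocyclohexane) closes first, then ring A, ended by a silyl enol ether. The same reagent turns the side-chain bromohydrin into CHBr–CMe2Cl.
3. 14 ⇐ Claisen–Schmidt union of 3,5-dibromosalicylaldehyde with methyl ketone 9, then 1,4-hydrosilylation and bromide opening of both epoxides.
4. 9 ⇐ key C–C bond C4–C5: the sulfonyl-stabilised farnesyl C1 carbanion (farnesyl C1 with its polarity reversed) opens propylene oxide, and the sulfone is removed in the same flask.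
5. The sulfone also deactivates the neighbouring alkene, so one double Shi epoxidation of farnesyl phenyl sulfone sets C10, C11 and C14.

Assumption: chain atoms are labelled C1 (benzylic CH2) to C15 (CMe2Cl) as in the open-chain precursor ArC1H2–C2–C3–C4–C5–C6=C7(Me)–C8–C9–C10–C11(Me)–C12–C13–C14–C15Me2, and the L-fructose-derived (ent-)Shi ketone is taken as a purchasable catalyst.

Step 1
Reactants: 1 (2E,6E)-farnesyl bromide; 2 sodium benzenesulfinate
Product: 3 (2E,6E)-farnesyl phenyl sulfone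
Conditions: DMF, 0 °C → rt
Reagents that add atoms: none
Why: SN2 S-alkylation of the sulfinate by the primary allylic bromide keeps both E alkenes; the sulfonyl group later deactivates the adjacent alkene, acidifies C5 and leaves tracelessly.

Step 2
Reactants: 3 (2E,6E)-farnesyl phenyl sulfone
Product: 4 (2E,6S,7S,10S)-6,7:10,11-diepoxyfarnesyl phenyl sulfone
Conditions: ent-Shi ketone (L-fructose-derived, 0.6 equiv), KHSO5 (Oxone), K2CO3, Bu4NHSO4, MeCN–CH2(OMe)2–aq. borate buffer (pH 10.5), 0 °C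
Reagents that add atoms: potassium peroxymonosulfate, [K+].[O-]S(=O)(=O)OO
Why: Shi asymmetric epoxidation: the electrophilic chiral dioxirane attacks only the two electron-rich trisubstituted alkenes (the allylic-sulfone alkene is inductively deactivated) through the spiro transition state, and the L-series ketone gives the S,S,S bis-epoxide that fixes C10, C11 and C14 (the D-fructose ketone would give the enantiomer).

Step 3
Reactants: 4 (2E,6S,7S,10S)-6,7:10,11-diepoxyfarnesyl phenyl sulfone; 5 (±)-propylene oxide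
Product: 8 (5E,9S,10S,13S)-9,10:13,14-diepoxy-6,10,14-trimethylpentadec-5-en-2-ol (epimers at C2), via lithiated sulfone 6 (not isolated), via hydroxy sulfone 7 (not isolated)
Conditions: n-BuLi, THF–DMPU, −78 °C; 5, −78 → 0 °C; then PdCl2[Ph2P(CH2)3PPh2] (5 mol %), LiBHEt3, −20 → 0 °C
Reagents that add atoms: none
Why: α-Sulfonyl carbanion alkylation (Julia/Biellmann type): the sulfonyl-stabilised allyl anion makes farnesyl C1 nucleophilic and opens the epoxide at CH2 by SN2, joining two carbons that are both electrophiles in their parent bromide and epoxide; zerovalent-palladium-catalysed allylic hydrogenolysis (π-allyl, hydride to the less substituted end, E alkene kept) then excises the sulfone, and the transient stereocentres at C3 and C5 need no control.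

Step 4
Reactants: 8 (5E,9S,10S,13S)-9,10:13,14-diepoxy-6,10,14-trimethylpentadec-5-en-2-ol
Product: 9 (5E,9S,10S,13S)-9,10:13,14-diepoxy-6,10,14-trimethylpentadec-5-en-2-one
Conditions: Pr4N[RuO4] (5 mol %), N-methylmorpholine N-oxide, 4 Å MS, CH2Cl2, rt
Reagents that add atoms: none
Why: Ley–Griffith oxidation of the secondary alcohol under neutral conditions, so the acid-labile trisubstituted epoxides survive.

Step 5
Reactants: 9 (5E,9S,10S,13S)-9,10:13,14-diepoxy-6,10,14-trimethylpentadec-5-en-2-one; 10 3,5-dibromo-2-hydroxybenzaldehyde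
Product: 12 (1E,6E,10S,11S,14S)-1-(3,5-dibromo-2-hydroxyphenyl)-10,11:14,15-diepoxy-7,11,15-trimethylhexadeca-1,6-dien-3-one, via aldol adduct 11 (not isolated)
Conditions: NaOH (aq), EtOH, rt → 40 °C; NH4Cl work-up
Reagents that add atoms: none
Why: Claisen–Schmidt crossed aldol condensation: under hydroxide the methyl α-carbon (not the methylene) adds to the non-enolisable aldehyde and E1cB dehydration gives the E enone; epoxides are inert to base.

Step 6
Reactants: 12 (1E,6E,10S,11S,14S)-enone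
Product: 13 (2Z,6E,10S,11S,14S)-1-[3,5-dibromo-2-(triethylsilyloxy)phenyl]-10,11:14,15-diepoxy-7,11,15-trimethyl-3-(triethylsilyloxy)hexadeca-2,6-diene
Conditions: Et3SiH (3 equiv), RhCl(PPh3)3 (2 mol %), THF, 50 °C
Reagents that add atoms: triethylsilane, CC[SiH](CC)CC
Why: Rh-catalysed 1,4-hydrosilylation of the s-cis enone (Ojima type) places the silyl enol ether regiospecifically at C2=C3 with Z geometry; the phenol is silylated in the same operation by dehydrogenative Si–O coupling.

Step 7
Reactants: 13 (2Z,6E,10S,11S,14S)-bis-epoxide bis(silyl ether)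
Product: 14 (2Z,6E,10R,11S,14R)-10,14-dibromo-1-[3,5-dibromo-2-(triethylsilyloxy)phenyl]-7,11,15-trimethyl-3-(triethylsilyloxy)hexadeca-2,6-diene-11,15-diol
Conditions: Li2NiBr4 (from LiBr + NiBr2), THF, 0 °C → rt; pH 7 buffer
Reagents that add atoms: dilithium tetrabromonickelate (divalent nickel), [Li+].[Li+].Br[Ni-2](Br)(Br)Br
Why: Soft bromide opens each trisubstituted epoxide by SN2 at the less substituted carbon (C10 and C14) with inversion (S → R), leaving tertiary alcohols at C11 and C15 anti to bromine.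

Step 8
Reactants: 14 (2Z,6E,10R,11S,14R)-bis-bromohydrin
Product: 16 (1S,4aS,5R,6R,8aR)-6-bromo-5-[(3R)-3-bromo-4-chloro-4-methylpentyl]-1-(3,5-dibromo-2-hydroxybenzyl)-5,8a-dimethyloctahydronaphthalen-2(1H)-one, via aryl silyl ether ketone 15 (not isolated)
Conditions: TiCl4 (4 equiv), 2,6-di-tert-butyl-4-methylpyridine, CH2Cl2, −78 → −45 °C; then 1 M HCl, THF, 0 °C
Reagents that add atoms: titanium tetrachloride, Cl[Ti](Cl)(Cl)Cl
Why: Proposed new method: TiCl4 ionises both tertiary alkoxides with anchimeric help from the anti bromine to give enantiopure bromonium ions; the C14/C15 ion can only collapse with chloride at the tertiary carbon (CHBr–CMe2Cl, C14 untouched), while the C10/C11 ion is attacked at C11, anti to bromine, by the C6=C7 alkene through a chair–chair transition state (trans ring fusion, axial methyls at C11 and C7, equatorial Br) and the C7 cation is captured at C2 by the Z silyl enol ether (CH2Ar equatorial), so C11, C6, C7 and C2 are set from C10; the closest known chemistry is Lewis-acid tert-alkylation of silyl enol ethers with tertiary chlorides and bromonium-initiated cation–olefin polycyclisation from enantiopure bromohydrins.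

Step 9
Reactants: 16 keto phenol
Product: 17 2,4-dibromo-6-{[(1R,4aS,5R,6R,8aS)-6-bromo-5-[(3R)-3-bromo-4-chloro-4-methylpentyl]-5,8a-dimethyl-2-methylidenedecahydronaphthalen-1-yl]methyl}phenol (target)
Conditions: Ph3PCH3Br, KN(SiMe3)2 (3.5 equiv ylide), THF–toluene, 0 °C → rt
Reagents that add atoms: methylenetriphenylphosphorane, C=P(c1ccccc1)(c1ccccc1)c1ccccc1 (made from methyltriphenylphosphonium bromide, C[P+](c1ccccc1)(c1ccccc1)c1ccccc1.[Br-])
Why: Wittig methylenation of the hindered ring ketone; the α-stereocentre already has the equatorial (thermodynamic) configuration and the equatorial ring bromide has no anti-periplanar hydrogen for E2.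

**Compound list**
1 | (2E,6E)-farnesyl bromide | CC(C)=CCC/C(C)=C/CC/C(C)=C/CBr | starting material
2 | sodium benzenesulfinate | [Na+].[O-]S(=O)c1ccccc1 | starting material
3 | (2E,6E)-farnesyl phenyl sulfone | CC(C)=CCC/C(C)=C/CC/C(C)=C/CS(=O)(=O)c1ccccc1 | intermediate
4 | (2E,6S,7S,10S)-6,7:10,11-diepoxyfarnesyl phenyl sulfone | O=S(=O)(C/C=C(\C)CC[C@@H]1O[C@@]1(C)CC[C@@H]1OC1(C)C)c1ccccc1 | intermediate
5 | (±)-propylene oxide (2-methyloxirane) | CC1CO1 | starting material
6 | α-lithio derivative of sulfone 4 | [Li]C(/C=C(\C)CC[C@@H]1O[C@@]1(C)CC[C@@H]1OC1(C)C)S(=O)(=O)c1ccccc1 | intermediate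
7 | (5E,9S,10S,13S)-9,10:13,14-diepoxy-6,10,14-trimethyl-4-(phenylsulfonyl)pentadec-5-en-2-ol (epimers at C2 and C4) | CC(O)CC(/C=C(\C)CC[C@@H]1O[C@@]1(C)CC[C@@H]1OC1(C)C)S(=O)(=O)c1ccccc1 | intermediate
8 | (5E,9S,10S,13S)-9,10:13,14-diepoxy-6,10,14-trimethylpentadec-5-en-2-ol (epimers at C2) | CC(O)CC/C=C(\C)CC[C@@H]1O[C@@]1(C)CC[C@@H]1OC1(C)C | intermediate
9 | (5E,9S,10S,13S)-9,10:13,14-diepoxy-6,10,14-trimethylpentadec-5-en-2-one | CC(=O)CC/C=C(\C)CC[C@@H]1O[C@@]1(C)CC[C@@H]1OC1(C)C | intermediate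
10 | 3,5-dibromo-2-hydroxybenzaldehyde | O=Cc1cc(Br)cc(Br)c1O | starting material
11 | (6E,10S,11S,14S)-1-(3,5-dibromo-2-hydroxyphenyl)-10,11:14,15-diepoxy-1-hydroxy-7,11,15-trimethylhexadec-6-en-3-one (aldol adduct, epimers at C1) | OC(CC(=O)CC/C=C(\C)CC[C@@H]1O[C@@]1(C)CC[C@@H]1OC1(C)C)c1cc(Br)cc(Br)c1O | intermediate
12 | (1E,6E,10S,11S,14S)-1-(3,5-dibromo-2-hydroxyphenyl)-10,11:14,15-diepoxy-7,11,15-trimethylhexadeca-1,6-dien-3-one | O=C(/C=C/c1cc(Br)cc(Br)c1O)CC/C=C(\C)CC[C@@H]1O[C@@]1(C)CC[C@@H]1OC1(C)C | intermediate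
13 | (2Z,6E,10S,11S,14S)-1-[3,5-dibromo-2-(triethylsilyloxy)phenyl]-10,11:14,15-diepoxy-7,11,15-trimethyl-3-(triethylsilyloxy)hexadeca-2,6-diene | CC[Si](CC)(CC)O/C(CC/C=C(\C)CC[C@@H]1O[C@@]1(C)CC[C@@H]1OC1(C)C)=C\Cc1cc(Br)cc(Br)c1O[Si](CC)(CC)CC | intermediate
14 | (2Z,6E,10R,11S,14R)-10,14-dibromo-1-[3,5-dibromo-2-(triethylsilyloxy)phenyl]-7,11,15-trimethyl-3-(triethylsilyloxy)hexadeca-2,6-diene-11,15-diol | CC[Si](CC)(CC)O/C(CC/C=C(\C)CC[C@@H](Br)[C@@](C)(O)CC[C@@H](Br)C(C)(C)O)=C\Cc1cc(Br)cc(Br)c1O[Si](CC)(CC)CC | intermediate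
15 | (1S,4aS,5R,6R,8aR)-6-bromo-5-[(3R)-3-bromo-4-chloro-4-methylpentyl]-1-[3,5-dibromo-2-(triethylsilyloxy)benzyl]-5,8a-dimethyloctahydronaphthalen-2(1H)-one | O=C1CC[C@@H]2[C@@](C)(CC[C@@H](Br)C(C)(C)Cl)[C@H](Br)CC[C@@]2(C)[C@@H]1Cc1cc(Br)cc(Br)c1O[Si](CC)(CC)CC | intermediate
16 | (1S,4aS,5R,6R,8aR)-6-bromo-5-[(3R)-3-bromo-4-chloro-4-methylpentyl]-1-(3,5-dibromo-2-hydroxybenzyl)-5,8a-dimethyloctahydronaphthalen-2(1H)-one | O=C1CC[C@@H]2[C@@](C)(CC[C@@H](Br)C(C)(C)Cl)[C@H](Br)CC[C@@]2(C)[C@@H]1Cc1cc(Br)cc(Br)c1O | intermediate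
17 | 2,4-dibromo-6-{[(1R,4aS,5R,6R,8aS)-6-bromo-5-[(3R)-3-bromo-4-chloro-4-methylpentyl]-5,8a-dimethyl-2-methylidenedecahydronaphthalen-1-yl]methyl}phenol | C=C1CC[C@@H]2[C@@](C)(CC[C@@H](Br)C(C)(C)Cl)[C@H](Br)CC[C@@]2(C)[C@@H]1Cc1cc(Br)cc(Br)c1O | target

**Totals:** 9 steps; longest linear sequence 9 steps (1 → 17; aldehyde 10 and epoxide 5 enter as purchased).

**Three steps most likely to fail, with fallbacks**

Step 8 (two bromonium events in one flask; premature chloride capture at C11, elimination or loss of the enol ether are the dangers). The fallback sets out from enone 12 and separates chloride installation from ring closure. Li2NiBr4 opens both epoxides of 12 to the bis-bromohydrin enone F4. SOCl2/pyridine with Bu4NCl at −40 °C converts both tertiary alcohols through the same bromonium ions into the bis(bromochloride) enone F5. Rh-catalysed hydrosilylation with Et3SiH then gives the bis(bromochloride) silyl enol ether F6. Catalytic SnCl4 (CH2Cl2, −78 °C) ionises the tertiary chlorides reversibly; only the C11 ion has an irreversible exit, closing both rings onto the silyl enol ether with loss of Et3SiCl. The route is rejoined at 15.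

Step 7 (SN2 of bromide at a secondary carbon next to a fully substituted epoxide carbon, with a silyl enol ether present). The fallback sets out from 13 and uses the opposite regiochemistry on purpose. MgBr2·OEt2 opens both epoxides at the tertiary carbon to the regioisomeric bis-bromohydrin F3 (tertiary bromides, secondary alcohols). Tf2O with 2,6-di-tert-butyl-4-methylpyridine and Bu4NCl at −78 °C then activates the secondary alcohols. The tertiary bromine bridges with inversion at C10/C14 to the same bromonium ions as in the main route, which are captured by chloride (C15) and by the polyene (C11). The route is rejoined at 15, bypassing 14.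

Step 3 (hydride in the presence of two epoxides during the in-flask desulfonylation). The fallback sets out from 4 and keeps the sulfonyl carbanion but changes electrophile and cleavage mode. Lithiated 4 is alkylated with 2-methoxyallyl bromide (from 2-methoxypropene and NBS), an acetonyl cation equivalent, to give the enol ether sulfone F1. Electron-transfer desulfonylation with Na(Hg)/Na2HPO4 in MeOH at −20 °C, which leaves epoxides alone, gives the enol ether F2. Aqueous oxalic acid on silica unmasks the methyl ketone. The route is rejoined at 9, with no oxidation step.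

**Further compounds**
F1 | step 3 | {[(5E,9S,10S,13S)-9,10:13,14-diepoxy-2-methoxy-6,10,14-trimethylpentadeca-1,5-dien-4-yl]sulfonyl}benzene | COC(=C)CC(/C=C(\C)CC[C@@H]1O[C@@]1(C)CC[C@@H]1OC1(C)C)S(=O)(=O)c1ccccc1
F2 | step 3 | (5E,9S,10S,13S)-9,10:13,14-diepoxy-2-methoxy-6,10,14-trimethylpentadeca-1,5-diene | COC(=C)CC/C=C(\C)CC[C@@H]1O[C@@]1(C)CC[C@@H]1OC1(C)C
F3 | step 7 | (2Z,6E,10S,11R,14S)-11,15-dibromo-1-[3,5-dibromo-2-(triethylsilyloxy)phenyl]-7,11,15-trimethyl-3-(triethylsilyloxy)hexadeca-2,6-diene-10,14-diol | CC[Si](CC)(CC)O/C(CC/C=C(\C)CC[C@H](O)[C@](C)(Br)CC[C@H](O)C(C)(C)Br)=C\Cc1cc(Br)cc(Br)c1O[Si](CC)(CC)CC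
F4 | step 8 | (1E,6E,10R,11S,14R)-10,14-dibromo-1-(3,5-dibromo-2-hydroxyphenyl)-11,15-dihydroxy-7,11,15-trimethylhexadeca-1,6-dien-3-one | O=C(/C=C/c1cc(Br)cc(Br)c1O)CC/C=C(\C)CC[C@@H](Br)[C@@](C)(O)CC[C@@H](Br)C(C)(C)O
F5 | step 8 | (1E,6E,10R,11S,14R)-10,14-dibromo-11,15-dichloro-1-(3,5-dibromo-2-hydroxyphenyl)-7,11,15-trimethylhexadeca-1,6-dien-3-one | O=C(/C=C/c1cc(Br)cc(Br)c1O)CC/C=C(\C)CC[C@@H](Br)[C@@](C)(Cl)CC[C@@H](Br)C(C)(C)Cl
F6 | step 8 | (2Z,6E,10R,11S,14R)-10,14-dibromo-11,15-dichloro-1-[3,5-dibromo-2-(triethylsilyloxy)phenyl]-7,11,15-trimethyl-3-(triethylsilyloxy)hexadeca-2,6-diene | CC[Si](CC)(CC)O/C(CC/C=C(\C)CC[C@@H](Br)[C@@](C)(Cl)CC[C@@H](Br)C(C)(C)Cl)=C\Cc1cc(Br)cc(Br)c1O[Si](CC)(CC)CC
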